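**Direct plan and its weak points**

A direct plan would keep rings A and B as bought arenes and close ring C between them. 1-[4-(Benzyloxy)-2,6-dihydroxyphenyl]ethan-1-one A1 would be condensed with 2,4-bis(benzyloxy)benzaldehyde A2 and the chalcone closed and dehydrogenated to the 5-hydroxyflavone A3. A3 would be iodinated at C6 to A4, A4 coupled with 2-methylbut-3-yn-2-ol A5 to the alkynylflavone A6, and A6 hydrogenated to the target.
(a) The condensation, oxa-Michael closure and dehydrogenation that turn A1 and A2 into A3 would stack three changes on a 2,6-dihydroxyacetophenone, and all they build is one C–C and one C–O bond of ring C.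
(b) The iodination of A3 would decide the place of the side chain late and only through a substituent effect: C6 against the equally activated C8, with chelation of the 5-OH as the sole bias.
(c) The Sonogashira coupling of A4 would put an alkyne next to a free phenol, where copper or palladium can close a furan. The hydrogenation of A6 would then have to saturate the alkyne, cleave three benzyl ethers and spare the propargylic C–O bond and the C2=C3 bond, all at once.

**Retrosynthetic overview of the new route**

- Ring A is not carried in; it is built last. Its bonds C4a–C5, C5–C6 and C7–C8 form in one operation by a ketene/ynol ether benzannulation. The precursors are a 2-aryl-4-pyranone (rings B and C) bearing a diazoacetyl group and a siloxyalkyne that already holds the whole 3-hydroxy-3-methylbutyl chain.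
- The feature that invites this: C6 carries the alkyl chain between the oxygen-bearing C5 and C7, and C8–H sits next to C8a. This is the 2-alkylresorcinol pattern that a vinylketene and a 1-siloxyalkyne deliver, with the new phenol at C5, peri to the C4 carbonyl.
- Order of rings: ring B is bought, ring C comes from cyclodehydration of a 1,3,5-triketone, and ring A closes last by 4π opening, 6π electrocyclisation and tautomerisation.
- By design there is no C6/C8 choice, no halogenation or cross-coupling beside a free phenol, no alkyne to hydrogenate and no chalcone. Deprotection is acid-free (fluoride, then hydrogenolysis), so the tertiary alcohol cannot close onto O5 or O7.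

Key step: step 7

Remark: the target is achiral, so no stereocentre has to be set. Compound 1, compound 8 and methyl 2,2-dimethoxypropanoate are taken to be commercial.

**Route**

Step 1
Reactants: 1 1-[2,4-bis(benzyloxy)phenyl]ethan-1-one
Product: 2 1-[2,4-bis(benzyloxy)phenyl]butane-1,3-dione
Conditions: NaH (2.5 equiv), EtOAc (3 equiv), THF, 0 °C to reflux; then aq. HCl
Reagents that add atoms: ethyl acetate (CCOC(C)=O)
Why: Crossed Claisen condensation in which the sodium enolate of the aryl methyl ketone is acetylated and the equilibrium is pulled over by deprotonation of the 1,3-diketone, the benzyl ethers being inert to NaH; no stereocentre is formed.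

Step 2
Reactants: 2 1-[2,4-bis(benzyloxy)phenyl]butane-1,3-dione
Product: 5 2-acetyl-6-[2,4-bis(benzyloxy)phenyl]-4H-pyran-4-one, via triketone ketal 3 (not isolated), via pyranone ketal 4 (not isolated)
Conditions: LiN(i-Pr)2 (3.1 equiv), THF, −78 to 0 °C; MeC(OMe)2CO2Me (1.3 equiv), −78 to 0 °C; aq. NH4Cl; then TsOH·H2O (10 mol%), MeOH, 50 °C; then 2 M HCl, THF, rt
Reagents that add atoms: methyl 2,2-dimethoxypropanoate (COC(=O)C(C)(OC)OC); water (O)
Why: Claisen acylation of the 1,3-diketone dianion at its terminal carbon by an ester that cannot enolise and is activated by its two α-alkoxy groups, then acid-catalysed cyclodehydration of the 1,3,5-triketone to the 4-pyranone while the ketal still masks the 1,2-dicarbonyl unit (so no furanone hemiketal can form), then ketal hydrolysis; no stereocentre is formed.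

Step 3
Reactants: 5 2-acetyl-6-[2,4-bis(benzyloxy)phenyl]-4H-pyran-4-one
Product: 7 6-[2,4-bis(benzyloxy)phenyl]-2-(2-diazoacetyl)-4H-pyran-4-one, via trifluoroacetyl ketone 6 (not isolated)
Conditions: LiN(SiMe3)2 (1.1 equiv), THF, −78 °C; CF3CO2CH2CF3 (1.2 equiv); aq. HCl; then MsN3 (1.5 equiv), Et3N (1.5 equiv), H2O (1 equiv), MeCN, rt
Reagents that add atoms: methanesulfonyl azide (CS(=O)(=O)N=[N+]=[N-])
Why: Detrifluoroacetylative Regitz diazo transfer, in which the lithium enolate of the methyl ketone is trifluoroacetylated and mesyl azide then delivers N2 to the activated methylene with loss of the trifluoroacetyl group as its sulfonamide, which avoids treating a conjugated acid chloride with diazomethane; no stereocentre is formed.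

Step 4
Reactants: 8 methyl pent-4-ynoate
Product: 9 2-methylhex-5-yn-2-ol
Conditions: MeMgBr (3.3 equiv), THF, 0 °C to rt; aq. NH4Cl
Reagents that add atoms: methylmagnesium bromide (C[Mg]Br)
Why: Double Grignard addition to the ester gives the tertiary alcohol, a third equivalent being consumed by the acetylenic C–H, which is restored on work-up; no stereocentre is formed.

Step 5
Reactants: 9 2-methylhex-5-yn-2-ol
Product: 10 triethyl[(2-methylhex-5-yn-2-yl)oxy]silane
Conditions: Et3SiOTf (1.2 equiv), 2,6-lutidine (2 equiv), CH2Cl2, −78 to 0 °C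
Reagents that add atoms: triethylsilyl trifluoromethanesulfonate (CC[Si](CC)(CC)OS(=O)(=O)C(F)(F)F)
Why: Silylation of a hindered tertiary alcohol with a silyl triflate and a hindered pyridine base, which masks a hydroxyl that would otherwise add to the ynol ether or to the ketene and which falls to fluoride later; no stereocentre is formed.

Step 6
Reactants: 10 triethyl[(2-methylhex-5-yn-2-yl)oxy]silane
Product: 13 5-methyl-5-(triethylsilyloxy)-1-(triisopropylsilyloxy)hex-1-yne, via lithium acetylide 11 (not isolated), via lithium ynolate 12 (not isolated)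
Conditions: n-BuLi (1.05 equiv), THF, −78 °C; t-BuOOLi (from t-BuOOH and LiN(SiMe3)2, 1.1 equiv), −78 to 0 °C; i-Pr3SiOTf (1.1 equiv), −78 to 0 °C
Reagents that add atoms: lithium tert-butyl peroxide (CC(C)(C)OO[Li]); triisopropylsilyl trifluoromethanesulfonate (CC(C)[Si](OS(=O)(=O)C(F)(F)F)(C(C)C)C(C)C)
Why: Electrophilic oxygenation of the lithium acetylide at the peroxide oxygen (loss of tert-butoxide) gives the lithium ynolate, which the bulky silyl triflate traps at oxygen and not at carbon, the triisopropylsilyl group being what makes the ynol ether isolable; no stereocentre is formed.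

Step 7
Reactants: 7 6-[2,4-bis(benzyloxy)phenyl]-2-(2-diazoacetyl)-4H-pyran-4-one, 13 5-methyl-5-(triethylsilyloxy)-1-(triisopropylsilyloxy)hex-1-yne
Product: 19 2-[2,4-bis(benzyloxy)phenyl]-5,7-dihydroxy-6-(3-hydroxy-3-methylbutyl)-4H-chromen-4-one, via pyranonylketene 14 (not isolated), via cyclobutenone 15 (not isolated), via dienylketene 16 (not isolated), via ring-A dienone 17 (not isolated), via bis-silyl flavone 18 (not isolated)
Conditions: 13 (1.5 equiv), hν (440 nm LEDs), ClCH2CH2Cl, rt; then 80 °C; then Bu4NF (4 equiv), THF, 0 °C to rt; aq. NH4Cl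
Reagents that add atoms: none
Why: Light of 440 nm should excite only the diazo ketone and trigger a Wolff rearrangement in which the pyranon-2-yl group migrates to give ketene 14; the electron-rich siloxyalkyne 13 adds to it in a regioselective [2+2] cycloaddition (its chain-bearing carbon bonds to the ketene carbonyl carbon) to give cyclobutenone 15, which at 80 °C opens by a conrotatory 4π electrocyclic reaction to dienylketene 16. Ring A is then closed by a disrotatory thermal 6π electrocyclisation of 16 onto C3 of the pyranone (bond C4a–C5), the doubly activated C4a–H of dienone 17 tautomerises at once to phenol 18 with its 5-OH held by the C4 carbonyl, and fluoride finally removes both silyl groups. The closest known reaction type is the Danheiser benzannulation in its diazo ketone form, in which aryl, heteroaryl and alkenyl diazomethyl ketones and triisopropylsiloxyalkynes give 2-alkyl-3-siloxyphenols fused to the migrating ring. The stereocentres at C4 of 15 and C4a of 17 are racemic and vanish on aromatisation, so no stereocontrol is needed. The selectivity the step needs is regiochemical and is secured by the substrate: the polarity of the ynol ether puts the chain carbon between the two oxygen-bearing carbons (C6 between C5 and C7), the ketene carbon can close only onto the one neighbouring ring carbon of the pyranone so that the new hydroxyl lands at C5 and C8 stays C–H, and the pyranone C2=C3 bond, far less aromatic than a benzene or furan bond, should enter the electrocyclisation readily.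

Step 8
Reactants: 19 2-[2,4-bis(benzyloxy)phenyl]-5,7-dihydroxy-6-(3-hydroxy-3-methylbutyl)-4H-chromen-4-one
Product: 20 2-(2,4-dihydroxyphenyl)-5,7-dihydroxy-6-(3-hydroxy-3-methylbutyl)-4H-chromen-4-one (target)
Conditions: H2 (1 atm), Pd/C (10 wt%), EtOAc/MeOH, rt
Reagents that add atoms: none
Why: Hydrogenolysis of the two aryl benzyl ethers over palladium on carbon, under which the C2=C3 bond of the flavone (a vinylogous ester) and the non-benzylic tertiary alcohol should stay untouched, and no acid is present that could close the side chain onto O5 or O7 as a chromane; no stereocentre is formed.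

**Compound list**

1 | 1-[2,4-bis(benzyloxy)phenyl]ethan-1-one | CC(=O)c1ccc(OCc2ccccc2)cc1OCc1ccccc1 | starting material
2 | 1-[2,4-bis(benzyloxy)phenyl]butane-1,3-dione | CC(=O)CC(=O)c1ccc(OCc2ccccc2)cc1OCc1ccccc1 | intermediate
3 | 1-[2,4-bis(benzyloxy)phenyl]-6,6-dimethoxyheptane-1,3,5-trione (triketone ketal) | COC(C)(OC)C(=O)CC(=O)CC(=O)c1ccc(OCc2ccccc2)cc1OCc1ccccc1 | intermediate (not isolated)
4 | 2-[2,4-bis(benzyloxy)phenyl]-6-(1,1-dimethoxyethyl)-4H-pyran-4-one (pyranone ketal) | COC(C)(OC)c1cc(=O)cc(-c2ccc(OCc3ccccc3)cc2OCc2ccccc2)o1 | intermediate (not isolated)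
5 | 2-acetyl-6-[2,4-bis(benzyloxy)phenyl]-4H-pyran-4-one | CC(=O)c1cc(=O)cc(-c2ccc(OCc3ccccc3)cc2OCc2ccccc2)o1 | intermediate
6 | 1-{6-[2,4-bis(benzyloxy)phenyl]-4-oxo-4H-pyran-2-yl}-4,4,4-trifluorobutane-1,3-dione (trifluoroacetyl ketone) | O=C(CC(=O)C(F)(F)F)c1cc(=O)cc(-c2ccc(OCc3ccccc3)cc2OCc2ccccc2)o1 | intermediate (not isolated)
7 | 6-[2,4-bis(benzyloxy)phenyl]-2-(2-diazoacetyl)-4H-pyran-4-one | [N-]=[N+]=CC(=O)c1cc(=O)cc(-c2ccc(OCc3ccccc3)cc2OCc2ccccc2)o1 | intermediate
8 | methyl pent-4-ynoate | C#CCCC(=O)OC | starting material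
9 | 2-methylhex-5-yn-2-ol | C#CCCC(C)(C)O | intermediate
10 | triethyl[(2-methylhex-5-yn-2-yl)oxy]silane | C#CCCC(C)(C)O[Si](CC)(CC)CC | intermediate
11 | [5-methyl-5-(triethylsilyloxy)hex-1-yn-1-yl]lithium (lithium acetylide) | [Li]C#CCCC(C)(C)O[Si](CC)(CC)CC | intermediate (not isolated)
12 | lithium 5-methyl-5-(triethylsilyloxy)hex-1-yn-1-olate (lithium ynolate) | [Li]OC#CCCC(C)(C)O[Si](CC)(CC)CC | intermediate (not isolated)
13 | 5-methyl-5-(triethylsilyloxy)-1-(triisopropylsilyloxy)hex-1-yne | CC[Si](CC)(CC)OC(C)(C)CCC#CO[Si](C(C)C)(C(C)C)C(C)C | intermediate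
14 | 2-{6-[2,4-bis(benzyloxy)phenyl]-4-oxo-4H-pyran-2-yl}ethen-1-one (pyranonylketene) | O=C=Cc1cc(=O)cc(-c2ccc(OCc3ccccc3)cc2OCc2ccccc2)o1 | intermediate (not isolated)
15 | 4-{6-[2,4-bis(benzyloxy)phenyl]-4-oxo-4H-pyran-2-yl}-2-[3-methyl-3-(triethylsilyloxy)butyl]-3-(triisopropylsilyloxy)cyclobut-2-en-1-one (racemic at C4) | O=C1C(CCC(C)(C)O[Si](CC)(CC)CC)=C(O[Si](C(C)C)(C(C)C)C(C)C)C1c1cc(=O)cc(-c2ccc(OCc3ccccc3)cc2OCc2ccccc2)o1 | intermediate (not isolated)
16 | dienylketene O=C=C(chain)–C(OSi(i-Pr)3)=CH–(pyranon-2-yl), with the ketene-bearing carbon and the pyranonyl group cis on the siloxy-substituted double bond | O=C=C(CCC(C)(C)O[Si](CC)(CC)CC)/C(O[Si](C(C)C)(C(C)C)C(C)C)=C\c1cc(=O)cc(-c2ccc(OCc3ccccc3)cc2OCc2ccccc2)o1 | intermediate (not isolated)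
17 | 2-[2,4-bis(benzyloxy)phenyl]-6-[3-methyl-3-(triethylsilyloxy)butyl]-7-(triisopropylsilyloxy)-4aH-chromene-4,5-dione (ring-A dienone, racemic at C4a) | O=C1C(CCC(C)(C)O[Si](CC)(CC)CC)=C(O[Si](C(C)C)(C(C)C)C(C)C)C=C2OC(-c3ccc(OCc4ccccc4)cc3OCc3ccccc3)=CC(=O)C12 | intermediate (not isolated)
18 | 2-[2,4-bis(benzyloxy)phenyl]-5-hydroxy-6-[3-methyl-3-(triethylsilyloxy)butyl]-7-(triisopropylsilyloxy)-4H-chromen-4-one | CC[Si](CC)(CC)OC(C)(C)CCc1c(O[Si](C(C)C)(C(C)C)C(C)C)cc2oc(-c3ccc(OCc4ccccc4)cc3OCc3ccccc3)cc(=O)c2c1O | intermediate (not isolated)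
19 | 2-[2,4-bis(benzyloxy)phenyl]-5,7-dihydroxy-6-(3-hydroxy-3-methylbutyl)-4H-chromen-4-one | CC(C)(O)CCc1c(O)cc2oc(-c3ccc(OCc4ccccc4)cc3OCc3ccccc3)cc(=O)c2c1O | intermediate
20 | 2-(2,4-dihydroxyphenyl)-5,7-dihydroxy-6-(3-hydroxy-3-methylbutyl)-4H-chromen-4-one (achiral) | CC(C)(O)CCc1c(O)cc2oc(-c3ccc(O)cc3O)cc(=O)c2c1O | target

**Summary**

Total step count: 8. Longest linear sequence: 5 steps (steps 1, 2, 3, 7, 8; the alkyne branch, steps 4, 5, 6, 7, 8, is equally long).

Steps most likely to fail:

Step 7 (key step). The light-driven Wolff rearrangement may be outrun by carbene reactions with the alkyne or by photoreactions of the arylpyranone, or the ketene may dimerise before it meets the ynol ether. As a fallback, the ketene would be made in the dark and apart from the alkyne. Setting out from 7, a Wolff rearrangement catalysed by silver benzoate (PhCO2Ag) with Et3N in aqueous dioxane (the homologation half of the Arndt–Eistert reaction) would give {6-[2,4-bis(benzyloxy)phenyl]-4-oxo-4H-pyran-2-yl}acetic acid F1. Oxalyl chloride at 0 °C would give {6-[2,4-bis(benzyloxy)phenyl]-4-oxo-4H-pyran-2-yl}acetyl chloride F2. Slow addition of F2 to 13 and i-Pr2NEt in toluene at 60–80 °C would generate ketene 14 by dehydrochlorination. The fallback comes back to the route at 14, which goes on through 15 to 19 as in step 7.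

Step 6. Oxygen transfer to the acetylide may stay incomplete, or the ynolate may be silylated at carbon to a silylketene. As a fallback, the ynolate would be reached by a carbenoid rearrangement and not by an oxidation. Setting out from 10, dibromohydration of the terminal alkyne (N-bromosuccinimide, buffered MeCN/H2O, rt) would give 1,1-dibromo-5-methyl-5-(triethylsilyloxy)hexan-2-one F3. Deprotonation with LiN(SiMe3)2 and bromine–lithium exchange with n-BuLi would start the 1,2-shift known from the Kowalski ester homologation and give lithium ynolate 12. The fallback comes back to the route at 12, before silylation to 13.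

Step 2. The dianion may be acylated only sluggishly by the hindered ketal ester, or the 1,2-dicarbonyl unit may be unmasked too early and divert to furanone hemiketals before the pyranone closes. As a fallback, the carbon that becomes C5 would come from an oxalate and the diazo carbon from diazomethane. Setting out from 2, Claisen condensation with diethyl oxalate (NaOEt, EtOH) would give ethyl 6-[2,4-bis(benzyloxy)phenyl]-2,4,6-trioxohexanoate F4. HCl in EtOH would close it to ethyl 6-[2,4-bis(benzyloxy)phenyl]-4-oxo-4H-pyran-2-carboxylate F5. LiOH in aqueous THF at 0 °C would give 6-[2,4-bis(benzyloxy)phenyl]-4-oxo-4H-pyran-2-carboxylic acid F6, and oxalyl chloride would give 6-[2,4-bis(benzyloxy)phenyl]-4-oxo-4H-pyran-2-carbonyl chloride F7. Excess diazomethane in Et2O/THF at 0 °C would then give diazo ketone 7. The fallback comes back to the route at 7 and replaces steps 2 and 3.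

**Further compounds**

F1 | step 7 | {6-[2,4-bis(benzyloxy)phenyl]-4-oxo-4H-pyran-2-yl}acetic acid | OC(=O)Cc1cc(=O)cc(-c2ccc(OCc3ccccc3)cc2OCc2ccccc2)o1
F2 | step 7 | {6-[2,4-bis(benzyloxy)phenyl]-4-oxo-4H-pyran-2-yl}acetyl chloride | ClC(=O)Cc1cc(=O)cc(-c2ccc(OCc3ccccc3)cc2OCc2ccccc2)o1
F3 | step 6 | 1,1-dibromo-5-methyl-5-(triethylsilyloxy)hexan-2-one | BrC(Br)C(=O)CCC(C)(C)O[Si](CC)(CC)CC
F4 | step 2 | ethyl 6-[2,4-bis(benzyloxy)phenyl]-2,4,6-trioxohexanoate | CCOC(=O)C(=O)CC(=O)CC(=O)c1ccc(OCc2ccccc2)cc1OCc1ccccc1
F5 | step 2 | ethyl 6-[2,4-bis(benzyloxy)phenyl]-4-oxo-4H-pyran-2-carboxylate | CCOC(=O)c1cc(=O)cc(-c2ccc(OCc3ccccc3)cc2OCc2ccccc2)o1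
F6 | step 2 | 6-[2,4-bis(benzyloxy)phenyl]-4-oxo-4H-pyran-2-carboxylic acid | OC(=O)c1cc(=O)cc(-c2ccc(OCc3ccccc3)cc2OCc2ccccc2)o1
F7 | step 2 | 6-[2,4-bis(benzyloxy)phenyl]-4-oxo-4H-pyran-2-carbonyl chloride | ClC(=O)c1cc(=O)cc(-c2ccc(OCc3ccccc3)cc2OCc2ccccc2)o1
A1 | direct plan | 1-[4-(benzyloxy)-2,6-dihydroxyphenyl]ethan-1-one | CC(=O)c1c(O)cc(OCc2ccccc2)cc1O
A2 | direct plan | 2,4-bis(benzyloxy)benzaldehyde | O=Cc1ccc(OCc2ccccc2)cc1OCc1ccccc1
A3 | direct plan | 7-(benzyloxy)-2-[2,4-bis(benzyloxy)phenyl]-5-hydroxy-4H-chromen-4-one | O=c1cc(-c2ccc(OCc3ccccc3)cc2OCc2ccccc2)oc2cc(OCc3ccccc3)cc(O)c12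
A4 | direct plan | 7-(benzyloxy)-2-[2,4-bis(benzyloxy)phenyl]-5-hydroxy-6-iodo-4H-chromen-4-one | O=c1cc(-c2ccc(OCc3ccccc3)cc2OCc2ccccc2)oc2cc(OCc3ccccc3)c(I)c(O)c12
A5 | direct plan | 2-methylbut-3-yn-2-ol | C#CC(C)(C)O
A6 | direct plan | 7-(benzyloxy)-2-[2,4-bis(benzyloxy)phenyl]-5-hydroxy-6-(3-hydroxy-3-methylbut-1-yn-1-yl)-4H-chromen-4-one | O=c1cc(-c2ccc(OCc3ccccc3)cc2OCc2ccccc2)oc2cc(OCc3ccccc3)c(C#CC(C)(C)O)c(O)c12
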